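Labdane numbering is used (ring A: C1–C5 and C10; ring B: C5–C10). The route rests on disconnecting the ring-fusion bond C5–C10 together with C8–C9: a thermal intramolecular Diels–Alder reaction of an open-chain trienal closes ring B as the new cyclohexene and ring A through the tether in one operation and sets C5, C8, C9 and C10. It exploits the cis relation of the C10 methyl and the C9 side chain (an E-enal dienophile) and the cis-2,3-diol, carried as an acetonide from D-pantolactone, which fixes the diene face. The precursor is a linear enal with a 2-silyloxy diene, whose enol ether later becomes the C7=C8 alkene.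

Key step: step 13

Remark: all decalins are trans-fused with H-5, O-2 and O-3 on one face and the C10 methyl and C9 substituent on the other ((2S,3R,5S,9R,10S) in 25–29); ketene acetal 8 is used as the isomer mixture formed, because its geometry is lost in step 7, and the C8 configuration of 17–23 is transient.

Step 1
Reactants: 1 D-(−)-pantolactone
Product: 2 (3R)-4,4-dimethyl-3-(triethylsilyloxy)oxolan-2-one
Conditions: Et3SiCl, imidazole, DMF, 0 °C to rt
Reagents that add atoms: chlorotriethylsilane, CC[Si](Cl)(CC)CC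
Why: Silyl ether formation masks the future C3 oxygen with a group that survives the organometallic steps and is later removed by mild acid; the pantolactone stereocenter becomes C3 unchanged.

Step 2
Reactants: 2 (3R)-4,4-dimethyl-3-(triethylsilyloxy)oxolan-2-one
Product: 3 (2R)-4-hydroxy-N-methoxy-N,3,3-trimethyl-2-(triethylsilyloxy)butanamide
Conditions: MeNHOMe·HCl, AlMe3, CH2Cl2, 0 °C to rt; aqueous work-up; used at once
Reagents that add atoms: N,O-dimethylhydroxylamine hydrochloride, CNOC.Cl
Why: Weinreb aminolysis of the lactone by the aluminium amide frees the primary alcohol (future C5) and turns the carbonyl (future C2) into an amide that can be reduced to the aldehyde; no stereocenter is touched.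

Step 3
Reactants: 3 (2R)-4-hydroxy-N-methoxy-N,3,3-trimethyl-2-(triethylsilyloxy)butanamide
Product: 4 (2R)-N-methoxy-N,3,3-trimethyl-4-oxo-2-(triethylsilyloxy)butanamide
Conditions: TEMPO (cat.), PhI(OAc)2, CH2Cl2, rt
Reagents that add atoms: none
Why: Nitroxyl-catalysed (TEMPO) oxidation of the neopentyl primary alcohol stops at the aldehyde, which has no α-hydrogen and cannot enolise.

Step 4
Reactants: 4 (2R)-N-methoxy-N,3,3-trimethyl-4-oxo-2-(triethylsilyloxy)butanamide
Product: 5 (2R)-N-methoxy-N,3,3-trimethyl-2-(triethylsilyloxy)pent-4-enamide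
Conditions: Ph3PCH3Br, KN(SiMe3)2, THF, 0 °C; then 4, −78 °C to rt
Reagents that add atoms: methyltriphenylphosphonium bromide, C[P+](c1ccccc1)(c1ccccc1)c1ccccc1.[Br-]
Why: Wittig methylenation of the aldehyde, which reacts far faster with the ylide than the Weinreb amide, installs the vinyl group that later becomes the C5=C6 end of the diene.

Step 5
Reactants: 5 (2R)-N-methoxy-N,3,3-trimethyl-2-(triethylsilyloxy)pent-4-enamide
Product: 6 (2R)-3,3-dimethyl-2-(triethylsilyloxy)pent-4-enal
Conditions: i-Bu2AlH, THF, −78 °C; aqueous work-up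
Reagents that add atoms: none
Why: Weinreb amide reduction stops at the aldehyde because the chelated tetrahedral aluminium adduct collapses only on work-up; the α-silyloxy stereocenter is kept at low temperature.

Step 6
Reactants: 7 methyl 3-methylbut-2-enoate
Product: 8 [(1-methoxy-3-methylbuta-1,3-dien-1-yl)oxy]trimethylsilane
Conditions: LiN(i-Pr)2, THF, −78 °C; then Me3SiCl
Reagents that add atoms: chlorotrimethylsilane, C[Si](C)(C)Cl
Why: γ-Deprotonation of the senecioate and O-silylation (silyl dienolate formation) give the vinylogous ketene acetal for the next step.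

Step 7
Reactants: 6 (2R)-3,3-dimethyl-2-(triethylsilyloxy)pent-4-enal; 8 [(1-methoxy-3-methylbuta-1,3-dien-1-yl)oxy]trimethylsilane
Product: 9 methyl (2E,5S,6R)-5-hydroxy-3,7,7-trimethyl-6-(triethylsilyloxy)nona-2,8-dienoate
Conditions: BF3·OEt2, CH2Cl2/Et2O, −78 °C; then aq. NaHCO3
Reagents that add atoms: none
Why: Vinylogous Mukaiyama aldol reaction: the dienolate attacks through its γ-carbon in the s-trans form, which should give the E-enoate, and approaches the BF3-bound aldehyde anti to the C–O bond and past the hydrogen instead of the tert-alkyl group (polar Felkin–Anh/Cornforth control), which should set the new carbinol (future C2) anti to the silyloxy group.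

Step 8
Reactants: 9 methyl (2E,5S,6R)-5-hydroxy-3,7,7-trimethyl-6-(triethylsilyloxy)nona-2,8-dienoate
Product: 11 methyl (2E)-4-[(4S,5R)-2,2-dimethyl-5-(2-methylbut-3-en-2-yl)-1,3-dioxolan-4-yl]-3-methylbut-2-enoate, via diol ester 10 (not isolated)
Conditions: CSA (cat.), MeOH, rt; then 2,2-dimethoxypropane, acetone, rt
Reagents that add atoms: 2,2-dimethoxypropane, COC(C)(C)OC
Why: Acid methanolysis of the triethylsilyl ether followed by acetonide formation ties the anti-diol into a cis-dioxolane, a temporary ring that presets the gauche C2–C3 bond of ring A; no stereocenter changes.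

Step 9
Reactants: 11 methyl (2E)-4-[(4S,5R)-2,2-dimethyl-5-(2-methylbut-3-en-2-yl)-1,3-dioxolan-4-yl]-3-methylbut-2-enoate; 12 pent-1-en-3-one
Product: 13 methyl (2E)-4-[(4S,5R)-2,2-dimethyl-5-[(3E)-2-methyl-5-oxohept-3-en-2-yl]-1,3-dioxolan-4-yl]-3-methylbut-2-enoate
Conditions: second-generation Hoveyda–Grubbs catalyst (5 mol %), excess 12, CH2Cl2, 40 °C
Reagents that add atoms: none
Why: Olefin cross-metathesis between the monosubstituted neopentyl alkene and the vinyl ketone should give the E-enone, while the trisubstituted enoate alkene is inert.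

Step 10
Reactants: 13 methyl (2E)-4-[(4S,5R)-2,2-dimethyl-5-[(3E)-2-methyl-5-oxohept-3-en-2-yl]-1,3-dioxolan-4-yl]-3-methylbut-2-enoate
Product: 14 methyl (2E)-4-[(4S,5R)-5-[(3E,5Z)-5-(tert-butyldimethylsilyloxy)-2-methylhepta-3,5-dien-2-yl]-2,2-dimethyl-1,3-dioxolan-4-yl]-3-methylbut-2-enoate
Conditions: TBSOTf, Et3N, CH2Cl2, −78 to 0 °C
Reagents that add atoms: tert-butyldimethylsilyl triflate, CC(C)(C)[Si](C)(C)OS(=O)(=O)C(F)(F)F
Why: Soft enolisation and O-silylation of the ethyl ketone (silyl enol ether formation) can occur only on the ethyl side because C4 is quaternary, and should give the Z enol ether, a 2-silyloxy diene with its methyl group pointing outward.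

Step 11
Reactants: 14 methyl (2E)-4-[(4S,5R)-5-[(3E,5Z)-5-(tert-butyldimethylsilyloxy)-2-methylhepta-3,5-dien-2-yl]-2,2-dimethyl-1,3-dioxolan-4-yl]-3-methylbut-2-enoate
Product: 15 (2E)-4-[(4S,5R)-5-[(3E,5Z)-5-(tert-butyldimethylsilyloxy)-2-methylhepta-3,5-dien-2-yl]-2,2-dimethyl-1,3-dioxolan-4-yl]-3-methylbut-2-en-1-ol
Conditions: i-Bu2AlH, CH2Cl2, −78 °C; aqueous work-up
Reagents that add atoms: none
Why: 1,2-Reduction of the conjugated ester with the aluminium hydride gives the allylic alcohol; the silyl dienol ether and the acetonide are inert to it.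

Step 12
Reactants: 15 (2E)-4-[(4S,5R)-5-[(3E,5Z)-5-(tert-butyldimethylsilyloxy)-2-methylhepta-3,5-dien-2-yl]-2,2-dimethyl-1,3-dioxolan-4-yl]-3-methylbut-2-en-1-ol
Product: 16 (2E)-4-[(4S,5R)-5-[(3E,5Z)-5-(tert-butyldimethylsilyloxy)-2-methylhepta-3,5-dien-2-yl]-2,2-dimethyl-1,3-dioxolan-4-yl]-3-methylbut-2-enal
Conditions: MnO2, CH2Cl2, rt
Reagents that add atoms: none
Why: Allylic alcohol oxidation with MnO2 gives the E-enal under neutral conditions that leave the electron-rich diene alone.

Step 13
Reactants: 16 (2E)-4-[(4S,5R)-5-[(3E,5Z)-5-(tert-butyldimethylsilyloxy)-2-methylhepta-3,5-dien-2-yl]-2,2-dimethyl-1,3-dioxolan-4-yl]-3-methylbut-2-enal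
Product: 17 7-(tert-butyldimethylsilyloxy)-2,3-(isopropylidenedioxy)-12,13,14,15,16-pentanorlabd-6-en-11-al (8-methyl and 9-formyl on the face of the C10 methyl)
Conditions: toluene (0.005 M), BHT (cat.), 150 °C, sealed tube, base-washed glass
Reagents that add atoms: none
Why: A thermal, concerted but asynchronous [4+2] cycloaddition joins the C5=C6–C7=C8 silyloxy diene and the C9=C10 E-enal, forming C5–C10 and C8–C9 in one suprafacial event (intramolecular Diels–Alder reaction). The closest known reaction type is the type 1 intramolecular Diels–Alder reaction of 1,7,9-decatrienes with a terminally activated dienophile, the usual entry to trans-decalins with an angular methyl group. Ring B closes as the six-membered cycloadduct ring and ring A as the six-membered ring spanned by the four-atom tether C1–C4 (fused mode), whose gauche C2–C3 bond is preset by the cis-dioxolane and whose folding is helped by the C4 gem-dimethyl group. C9 and C10 follow from the E geometry of the dienophile (formyl and methyl stay cis), the trans fusion at C5/C10 from the endo position of the formyl group over a chair-like tether, and C8 (transient) from the Z enol ether. The absolute sense comes from the dioxolane carbons, because only one diene face lets O-2 sit equatorial on the forming ring A, whereas the other would press it axially against the C10 methyl and the axial C4 methyl. The step needs endo and facial selectivity, which the E-dienophile and the dioxolane should secure; the silyloxy group is carried as the latent C7 ketone and does not reinforce the tether-imposed regiochemistry, so heating at high dilution is required.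

Step 14
Reactants: 17 7-(tert-butyldimethylsilyloxy)-2,3-(isopropylidenedioxy)-12,13,14,15,16-pentanorlabd-6-en-11-al
Product: 18 7-(tert-butyldimethylsilyloxy)-2,3-(isopropylidenedioxy)-13,14,15,16-tetranorlabda-6,11-diene
Conditions: Ph3PCH3Br, KN(SiMe3)2, THF, 0 °C to rt
Reagents that add atoms: methyltriphenylphosphonium bromide, C[P+](c1ccccc1)(c1ccccc1)c1ccccc1.[Br-]
Why: Wittig methylenation of the hindered C11 aldehyde adds C12 while the C7 carbonyl stays masked as its silyl enol ether; the equatorial C9 configuration is the stable one, so the basic ylide should not erode it.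

Step 15
Reactants: 19 methyl 3-oxobutanoate (methyl acetoacetate)
Product: 20 methyl (2E)-3-(trifluoromethylsulfonyloxy)but-2-enoate
Conditions: Tf2O, aq. Me4NOH, hexanes, 5 °C
Reagents that add atoms: triflic anhydride, O=S(=O)(OS(=O)(=O)C(F)(F)F)C(F)(F)F
Why: O-Sulfonylation of the β-keto ester enolate (enol triflate formation) with a non-coordinating tetramethylammonium counter-ion goes through the open, non-chelated enolate and should give the E-enol triflate.

Step 16
Reactants: 18 7-(tert-butyldimethylsilyloxy)-2,3-(isopropylidenedioxy)-13,14,15,16-tetranorlabda-6,11-diene; 20 methyl (2E)-3-(trifluoromethylsulfonyloxy)but-2-enoate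
Product: 22 methyl (13E)-7-(tert-butyldimethylsilyloxy)-2,3-(isopropylidenedioxy)labda-6,13-dien-15-oate, via alkylborane 21 (not isolated)
Conditions: 9-BBN, THF, rt; then 20, PdCl2(dppf) (5 mol %), aq. K3PO4, DMF, rt to 40 °C
Reagents that add atoms: none
Why: Anti-Markovnikov hydroboration of the only monosubstituted alkene, then B-alkyl Suzuki–Miyaura coupling with the enol triflate with retention of its geometry, completes the side chain with the 13E double bond.

Step 17
Reactants: 22 methyl (13E)-7-(tert-butyldimethylsilyloxy)-2,3-(isopropylidenedioxy)labda-6,13-dien-15-oate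
Product: 23 methyl (13E)-2,3-(isopropylidenedioxy)-7-oxolabd-13-en-15-oate
Conditions: Bu4NF, AcOH, THF, 0 °C
Reagents that add atoms: none
Why: Fluoride-induced cleavage of the silyl enol ether with protonation at C6 releases the C7 ketone without touching C8 or the acetonide.

Step 18
Reactants: 23 methyl (13E)-2,3-(isopropylidenedioxy)-7-oxolabd-13-en-15-oate
Product: 24 methyl (13E)-2,3-(isopropylidenedioxy)-7-(trifluoromethylsulfonyloxy)labda-7,13-dien-15-oate
Conditions: Tf2O, 2,6-di-tert-butyl-4-methylpyridine, CH2Cl2, 0 °C to rt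
Reagents that add atoms: triflic anhydride, O=S(=O)(OS(=O)(=O)C(F)(F)F)C(F)(F)F
Why: Enol triflate formation under equilibrating conditions (Tf2O with a hindered pyridine) should favour the more substituted C7=C8 enol triflate, helped by loss of the 1,3-diaxial contact between the C8 and C10 methyl groups; the C8 stereocenter is erased.

Step 19
Reactants: 24 methyl (13E)-2,3-(isopropylidenedioxy)-7-(trifluoromethylsulfonyloxy)labda-7,13-dien-15-oate
Product: 25 methyl (13E)-2,3-(isopropylidenedioxy)labda-7,13-dien-15-oate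
Conditions: Pd(OAc)2 (5 mol %), PPh3, HCO2H, Bu3N, DMF, 60 °C
Reagents that add atoms: none
Why: Palladium-catalysed formate reduction of the vinyl triflate replaces the triflate by hydrogen without moving the C7=C8 double bond.

Step 20
Reactants: 25 methyl (13E)-2,3-(isopropylidenedioxy)labda-7,13-dien-15-oate
Product: 27 (13E)-2,3-dihydroxylabda-7,13-dien-15-oic acid, via acetonide acid 26 (not isolated)
Conditions: LiOH, THF/MeOH/H2O, 45 °C; then 2 M HCl to pH 1, THF, rt
Reagents that add atoms: lithium hydroxide, [Li+].[OH-]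
Why: Ester saponification followed by acid-catalysed acetonide hydrolysis in the same flask; dilute aqueous acid should leave both trisubstituted alkenes in place.

Step 21
Reactants: 27 (13E)-2,3-dihydroxylabda-7,13-dien-15-oic acid
Product: 29 (13E)-2,3-diacetoxylabda-7,13-dien-15-oic acid (CNP0321684.1), via mixed anhydride 28 (not isolated)
Conditions: Ac2O, pyridine, DMAP (cat.), CH2Cl2, rt; then H2O, THF, rt
Reagents that add atoms: acetic anhydride, CC(=O)OC(C)=O
Why: DMAP-catalysed acetylation esterifies both hydroxyls, including the hindered axial C3–OH, and the mixed anhydride formed at the carboxyl group is hydrolysed back to the acid on aqueous stirring.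

Compound list
1 | D-(−)-pantolactone, (3R)-3-hydroxy-4,4-dimethyloxolan-2-one | CC1(C)COC(=O)[C@@H]1O | starting material
2 | (3R)-4,4-dimethyl-3-(triethylsilyloxy)oxolan-2-one | CC1(C)COC(=O)[C@@H]1O[Si](CC)(CC)CC | intermediate
3 | (2R)-4-hydroxy-N-methoxy-N,3,3-trimethyl-2-(triethylsilyloxy)butanamide | CON(C)C(=O)[C@H](O[Si](CC)(CC)CC)C(C)(C)CO | intermediate
4 | (2R)-N-methoxy-N,3,3-trimethyl-4-oxo-2-(triethylsilyloxy)butanamide | CON(C)C(=O)[C@H](O[Si](CC)(CC)CC)C(C)(C)C=O | intermediate
5 | (2R)-N-methoxy-N,3,3-trimethyl-2-(triethylsilyloxy)pent-4-enamide | CON(C)C(=O)[C@H](O[Si](CC)(CC)CC)C(C)(C)C=C | intermediate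
6 | (2R)-3,3-dimethyl-2-(triethylsilyloxy)pent-4-enal | O=C[C@H](O[Si](CC)(CC)CC)C(C)(C)C=C | intermediate
7 | methyl 3-methylbut-2-enoate | COC(=O)C=C(C)C | starting material
8 | [(1-methoxy-3-methylbuta-1,3-dien-1-yl)oxy]trimethylsilane (isomer mixture at C1=C2) | COC(O[Si](C)(C)C)=CC(C)=C | intermediate
9 | methyl (2E,5S,6R)-5-hydroxy-3,7,7-trimethyl-6-(triethylsilyloxy)nona-2,8-dienoate | COC(=O)/C=C(\C)C[C@H](O)[C@H](O[Si](CC)(CC)CC)C(C)(C)C=C | intermediate
10 | methyl (2E,5S,6R)-5,6-dihydroxy-3,7,7-trimethylnona-2,8-dienoate | COC(=O)/C=C(\C)C[C@H](O)[C@H](O)C(C)(C)C=C | intermediate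
11 | methyl (2E)-4-[(4S,5R)-2,2-dimethyl-5-(2-methylbut-3-en-2-yl)-1,3-dioxolan-4-yl]-3-methylbut-2-enoate | COC(=O)/C=C(\C)C[C@@H]1OC(C)(C)O[C@@H]1C(C)(C)C=C | intermediate
12 | pent-1-en-3-one (ethyl vinyl ketone) | CCC(=O)C=C | starting material
13 | methyl (2E)-4-[(4S,5R)-2,2-dimethyl-5-[(3E)-2-methyl-5-oxohept-3-en-2-yl]-1,3-dioxolan-4-yl]-3-methylbut-2-enoate | COC(=O)/C=C(\C)C[C@@H]1OC(C)(C)O[C@@H]1C(C)(C)/C=C/C(=O)CC | intermediate
14 | methyl (2E)-4-[(4S,5R)-5-[(3E,5Z)-5-(tert-butyldimethylsilyloxy)-2-methylhepta-3,5-dien-2-yl]-2,2-dimethyl-1,3-dioxolan-4-yl]-3-methylbut-2-enoate | COC(=O)/C=C(\C)C[C@@H]1OC(C)(C)O[C@@H]1C(C)(C)/C=C/C(O[Si](C)(C)C(C)(C)C)=C/C | intermediate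
15 | (2E)-4-[(4S,5R)-5-[(3E,5Z)-5-(tert-butyldimethylsilyloxy)-2-methylhepta-3,5-dien-2-yl]-2,2-dimethyl-1,3-dioxolan-4-yl]-3-methylbut-2-en-1-ol | OC/C=C(\C)C[C@@H]1OC(C)(C)O[C@@H]1C(C)(C)/C=C/C(O[Si](C)(C)C(C)(C)C)=C/C | intermediate
16 | (2E)-4-[(4S,5R)-5-[(3E,5Z)-5-(tert-butyldimethylsilyloxy)-2-methylhepta-3,5-dien-2-yl]-2,2-dimethyl-1,3-dioxolan-4-yl]-3-methylbut-2-enal | O=C/C=C(\C)C[C@@H]1OC(C)(C)O[C@@H]1C(C)(C)/C=C/C(O[Si](C)(C)C(C)(C)C)=C/C | intermediate
17 | 7-(tert-butyldimethylsilyloxy)-2,3-(isopropylidenedioxy)-12,13,14,15,16-pentanorlabd-6-en-11-al; trans-fused; 8-methyl, 9-formyl and 10-methyl on one face, H-5, O-2 and O-3 on the other | CC1(C)O[C@H]2C[C@@]3(C)[C@H](C=O)[C@H](C)C(O[Si](C)(C)C(C)(C)C)=C[C@@H]3C(C)(C)[C@H]2O1 | intermediate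
18 | 7-(tert-butyldimethylsilyloxy)-2,3-(isopropylidenedioxy)-13,14,15,16-tetranorlabda-6,11-diene (9-vinyl analogue of 17) | CC1(C)O[C@H]2C[C@@]3(C)[C@H](C=C)[C@H](C)C(O[Si](C)(C)C(C)(C)C)=C[C@@H]3C(C)(C)[C@H]2O1 | intermediate
19 | methyl 3-oxobutanoate (methyl acetoacetate) | COC(=O)CC(C)=O | starting material
20 | methyl (2E)-3-(trifluoromethylsulfonyloxy)but-2-enoate | COC(=O)/C=C(\C)OS(=O)(=O)C(F)(F)F | intermediate
21 | B-alkyl-9-borabicyclo[3.3.1]nonane from 18 (boron on C12) | CC1(C)O[C@H]2C[C@@]3(C)[C@H](CCB4C5CCCC4CCC5)[C@H](C)C(O[Si](C)(C)C(C)(C)C)=C[C@@H]3C(C)(C)[C@H]2O1 | intermediate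
22 | methyl (13E)-7-(tert-butyldimethylsilyloxy)-2,3-(isopropylidenedioxy)labda-6,13-dien-15-oate | CC1(C)O[C@H]2C[C@@]3(C)[C@H](CC/C(C)=C/C(=O)OC)[C@H](C)C(O[Si](C)(C)C(C)(C)C)=C[C@@H]3C(C)(C)[C@H]2O1 | intermediate
23 | methyl (13E)-2,3-(isopropylidenedioxy)-7-oxolabd-13-en-15-oate (8-methyl on the face of the C10 methyl) | CC1(C)O[C@H]2C[C@@]3(C)[C@H](CC/C(C)=C/C(=O)OC)[C@H](C)C(=O)C[C@@H]3C(C)(C)[C@H]2O1 | intermediate
24 | methyl (13E)-2,3-(isopropylidenedioxy)-7-(trifluoromethylsulfonyloxy)labda-7,13-dien-15-oate | CC1(C)O[C@H]2C[C@@]3(C)[C@H](CC/C(C)=C/C(=O)OC)C(C)=C(OS(=O)(=O)C(F)(F)F)C[C@@H]3C(C)(C)[C@H]2O1 | intermediate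
25 | methyl (13E)-2,3-(isopropylidenedioxy)labda-7,13-dien-15-oate | CC1(C)O[C@H]2C[C@@]3(C)[C@H](CC/C(C)=C/C(=O)OC)C(C)=CC[C@@H]3C(C)(C)[C@H]2O1 | intermediate
26 | (13E)-2,3-(isopropylidenedioxy)labda-7,13-dien-15-oic acid | CC1(C)O[C@H]2C[C@@]3(C)[C@H](CC/C(C)=C/C(=O)O)C(C)=CC[C@@H]3C(C)(C)[C@H]2O1 | intermediate
27 | (13E)-2,3-dihydroxylabda-7,13-dien-15-oic acid | O[C@H]1C[C@@]2(C)[C@H](CC/C(C)=C/C(=O)O)C(C)=CC[C@@H]2C(C)(C)[C@H]1O | intermediate
28 | acetic (13E)-2,3-diacetoxylabda-7,13-dien-15-oic anhydride | CC(=O)O[C@H]1C[C@@]2(C)[C@H](CC/C(C)=C/C(=O)OC(C)=O)C(C)=CC[C@@H]2C(C)(C)[C@H]1OC(C)=O | intermediate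
29 | (13E)-2,3-diacetoxylabda-7,13-dien-15-oic acid, (2S,3R,5S,9R,10S), CNP0321684.1 | CC(=O)O[C@H]1C[C@@]2(C)[C@H](CC/C(C)=C/C(=O)O)C(C)=CC[C@@H]2C(C)(C)[C@H]1OC(C)=O | target

Total step count: 21 (steps 6 and 15 prepare the two coupling partners).
Longest linear sequence: 19 steps (steps 1–5, 7–14 and 16–21).

Steps most likely to fail

1. Step 13. The C5–C10 bond joins a neopentyl diene terminus to a fully substituted dienophile carbon, so ring closure may be slower than thermal E/Z isomerisation or degradation of the enal and loss of the dienol silyl ether, and exo (cis-fused) closure may compete. Fallback: the cycloaddition is moved one oxidation level back. Ester 14, whose enoate is configurationally robust, would be heated in 1,2-dichlorobenzene (BHT, 190 °C) to give the methyl ester cycloadduct F1. Reduction with i-Bu2AlH (CH2Cl2, −78 °C) would give the primary alcohol F2, and Parikh–Doering oxidation (SO3·pyridine, DMSO, i-Pr2NEt) would return to aldehyde 17.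

2. Step 18. O-Sulfonylation may run under kinetic control toward the less substituted C6=C7 enol triflate, or equilibration may stop short. Fallback: the regiochemical decision is separated from the triflation. Ketone 23 would be equilibrated to the more substituted trimethylsilyl enol ether F3 (Me3SiCl, NaI, Et3N, MeCN, rt), which would be converted regiospecifically with CsF and PhNTf2 in DME into triflate 24.

3. Step 7. Facial selectivity in the addition to the α-silyloxy aldehyde may be poor if the steric Felkin mode (tert-alkyl group anti to the nucleophile) competes with the polar mode, which would give the C5 epimer of 9. Fallback: the carbinol is set by chelation-controlled reduction instead of by addition. The mixture of 9 and its C5 epimer would be oxidised with Dess–Martin periodinane to the ketone F4, and the silyl ether removed with HF·pyridine to give the α-hydroxy ketone F5. Zn(BH4)2 (Et2O, −20 °C) should then deliver hydride to the zinc chelate from the face away from the tert-alkyl group and give anti-diol 10, which is taken on to 11 with 2,2-dimethoxypropane as in step 8.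

Further compounds
F1 | step 13 | methyl 7-(tert-butyldimethylsilyloxy)-2,3-(isopropylidenedioxy)-12,13,14,15,16-pentanorlabd-6-en-11-oate | CC1(C)O[C@H]2C[C@@]3(C)[C@H](C(=O)OC)[C@H](C)C(O[Si](C)(C)C(C)(C)C)=C[C@@H]3C(C)(C)[C@H]2O1
F2 | step 13 | 7-(tert-butyldimethylsilyloxy)-2,3-(isopropylidenedioxy)-12,13,14,15,16-pentanorlabd-6-en-11-ol | CC1(C)O[C@H]2C[C@@]3(C)[C@H](CO)[C@H](C)C(O[Si](C)(C)C(C)(C)C)=C[C@@H]3C(C)(C)[C@H]2O1
F3 | step 18 | methyl (13E)-2,3-(isopropylidenedioxy)-7-(trimethylsilyloxy)labda-7,13-dien-15-oate | CC1(C)O[C@H]2C[C@@]3(C)[C@H](CC/C(C)=C/C(=O)OC)C(C)=C(O[Si](C)(C)C)C[C@@H]3C(C)(C)[C@H]2O1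
F4 | step 7 | methyl (2E,6R)-3,7,7-trimethyl-5-oxo-6-(triethylsilyloxy)nona-2,8-dienoate | COC(=O)/C=C(\C)CC(=O)[C@H](O[Si](CC)(CC)CC)C(C)(C)C=C
F5 | step 7 | methyl (2E,6R)-6-hydroxy-3,7,7-trimethyl-5-oxonona-2,8-dienoate | COC(=O)/C=C(\C)CC(=O)[C@H](O)C(C)(C)C=C
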